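(The readings are simulated with made-up constants, and the scatter is random.)

370 µM was the number I carried into spring and noon: the working catalyst, meaning the free catalyst charged less the impurity charged, taken one for one.

| setting | gamma | eta | theta | spring | noon |
|---|---|---|---|---|---|
| starting material | 0.050 M (fed, over 80 min) | 0.20 M (fed, over 80 min) | 0.10 M (fed, over 80 min) | 0.10 M | 0.10 M (fed, over 80 min) |
| free catalyst | 0.45 mol% | 0.45 mol% | 0.9 mol% | 0.45 mol% | 0.45 mol% |
| impurity | 80 µM | 80 µM | 80 µM | 80 µM | 80 µM |
| remark | run made earlier; the fed solution adds 1.0 times the starting volume | run made earlier; the fed solution adds 1.0 times the starting volume | run made earlier; the fed solution adds 1.0 times the starting volume | everything together at the start, the whole solution of starting material included, so that from the start the volume is larger by 1.0 times the starting volume | the fed solution adds 1.0 times the starting volume |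
| time |  |  |  | 80 min | 80 min |

- gamma (time / min: target / %): 3.00: 0; 10.0: 0; 15.0: 0.8; 25.0: 1.8; 40.0: 5.1; 50.0: 6.6
- eta (time / min: target / %): 8.00: 0.8; 15.0: 3.6; 25.0: 8.9; 30.0: 11.5; 40.0: 19.0; 50.0: 25.4
- theta (time / min: target / %): 4.00: 0.5; 8.00: 1.2; 15.0: 4.7; 25.0: 9.5; 50.0: 27.5

(scatter of a reading: 0.3 percentage points)

- amounts are per litre of the starting volume; all of the dose is in the solution fed
- the numbers in the tables scatter by 0.3 percentage points (one standard deviation)
- percentages count the whole charge, also what has not yet gone in

* which of the two ends with the higher amount of target, in percent of the starting material charged ("neither" if they lie within 2 percentage points) (spring / noon / neither)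
* target at the end, in percent of the starting material charged, spring
* target at the end, in percent of the starting material charged, noon

The runs looked contradictory: gamma and eta carry the same 0.45 mol% loading, yet at 50.0 min gamma stood at 6.6 % and eta at 25.4 %, while theta, with twice eta's loading on half its charge, stood within 2.1 percentage points of eta. Concentrations clear this up: c(free catalyst) charged is 900 µM in eta and 900 µM in theta, but 225 µM in gamma, so the percent curve follows catalyst concentration, as a pseudo-first-order rate in starting material does.

I wrote dp/dt = κs/V, with p and s the target and the starting material in the flask as fractions of the charge, and V the volume over the starting volume. The slope from 30.0 min to 50.0 min gave κ = 0.0336 min⁻¹ for eta, and the slope from 25.0 min to 50.0 min gave 0.00661 min⁻¹ for gamma. Their ratio, 5.08, exceeds the 4.00 of the charged catalyst and lies toward the 5.66 of working catalyst, gamma's rise being 4.8 points against a scatter of 0.3 points.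

Scaling eta by working catalyst gave κ = 0.0152 min⁻¹. For spring, 1 − exp(−κt/2.00) gave me 45.5 %. For noon, a = κ·80 min = 1.21, and s = (u − u^(−a))/(a + 1) at u = 2.00 gave me 29.1 %.

The forecast said spring, with 46 % against 30 %, both above mine, holding that “the impurity removes a fixed ~65–80 µM of catalyst”.

The flasks gave 45.8 % for spring and 29.9 % for noon, so spring ended higher.

    starting material + free catalyst ⇌ catalyst intermediate (K = 960 M⁻¹, k = 1.50 M⁻¹ s⁻¹)
    catalyst intermediate → free catalyst + target (k = 0.150 s⁻¹)
    free catalyst ⇌ dormant form (K = 0.810, k = 0.00520 s⁻¹)
    2 starting material → homo dimer (k = 1.50 × 10⁻⁶ M⁻¹ s⁻¹)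
    free catalyst + impurity → spent catalyst (k = 220 M⁻¹ s⁻¹)

In noon, free catalyst has a half-life against impurity of 0.66 min with the charges held, far shorter than the 80 min of the run. At the end of noon, impurity stands at 0 % of its own charge and spent catalyst at 17.8 % of the catalyst charged, where impurity charged over catalyst charged gives 17.8 %. A neighbour of spring with 320 µM of impurity has 130 µM of working catalyst, which reckons to 19.2 %, and that flask ended with spent catalyst at 71.1 % and target at 19.3 %.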